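The seven-membered ring carries oxygen at C8, between the quaternary C8a and C7, and at C4: a 2-oxyallyl unit (C8a–C8–C7) facing a 2-oxy-1,3-diene (C3a–C4–C5–C6), with the cyclopentane carbons C1–C3 as a three-atom tether between C8a and C3a. Both rings are therefore closed in one intramolecular (4+3) cycloaddition of a tertiary 2-ethoxyallyl cation with a tethered 2-silyloxydiene, which forms C3a–C8a and C6–C7 and delivers both ketones. The acyclic precursor comes from (S)-terpinen-4-ol, whose tertiary carbinol centre (C3) controls all other stereocentres; C6–C7 is later dehydrogenated to the ring alkene.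

Key step: step 7

Assumption: (S)-(+)-terpinen-4-ol is taken as purchasable in high enantiomeric purity; it is the only source of absolute configuration.

Numbering: all bicyclic compounds use the azulene numbering of the target (C1, C2 ring CH2; C3 carbinol carbon with isopropyl; C3a ring-fusion CH; C4 benzoyloxy carbon; C5 CH2; C6 methyl-bearing alkene carbon; C7 alkene CH; C8 angeloyloxy carbon; C8a methyl-bearing ring-fusion carbon).

Step 1
Reactants: 1 (S)-(+)-terpinen-4-ol; 2 triethylsilyl trifluoromethanesulfonate
Product: 3 (S)-terpinen-4-ol triethylsilyl ether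
Conditions: TESOTf, 2,6-lutidine, CH2Cl2, 0 °C to rt
Reagents that add atoms: triethylsilyl trifluoromethanesulfonate (2), CC[Si](CC)(CC)OS(=O)(=O)C(F)(F)F
Why: Silyl ether protection of the tertiary alcohol with a silyl triflate masks the hydroxyl, which would otherwise capture the allyl cation of step 7, and leaves the carbinol stereocentre untouched.

Step 2
Reactants: 3 (S)-terpinen-4-ol triethylsilyl ether; 4 ozone
Product: 5 (3S)-6-oxo-3-(propan-2-yl)-3-[(triethylsilyl)oxy]heptanal
Conditions: O3, CH2Cl2, −78 °C; then PPh3, −78 °C to rt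
Reagents that add atoms: ozone (4), [O-][O+]=O
Why: Ozonolysis with reductive work-up (Criegee cleavage) of the only C=C opens the ring to the methyl ketone (future C8a with its methyl) and the aldehyde (future C4) without touching the quaternary silyloxy centre.

Step 3
Reactants: 5 keto aldehyde; 6 (E)-1-bromoprop-1-ene
Product: 7 (5S,8E)-7-hydroxy-5-(propan-2-yl)-5-[(triethylsilyl)oxy]dec-8-en-2-one (both C7 epimers)
Conditions: CrCl2 (4 equiv), NiCl2 (2 mol %), DMF, rt
Reagents that add atoms: (E)-1-bromoprop-1-ene (6), C/C=C/Br
Why: In the Nozaki–Hiyama–Kishi coupling the alkenylchromium reagent adds to the aldehyde only (the methyl ketone is inert) with retention of the E geometry, and the new carbinol centre, formed as a mixture, is oxidised in step 5.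

Step 4
Reactants: 7 hydroxy ketone; 8 ethyl vinyl ether
Product: 9 (6S,9E)-2-ethoxy-3-methyl-6-(propan-2-yl)-6-[(triethylsilyl)oxy]undeca-1,9-diene-3,8-diol (mixture at C3 and C8)
Conditions: ethyl vinyl ether (4 equiv), t-BuLi (3 equiv), THF, −78 to 0 °C; then 7, −78 to −20 °C; aq. NaHCO3
Reagents that add atoms: ethyl vinyl ether (8), C=COCC, used as 1-ethoxyvinyllithium, [Li]C(=C)OCC
Why: 1,2-Addition of 1-ethoxyvinyllithium (an acyl anion equivalent) to the methyl ketone, after deprotonation of the free hydroxyl by the excess reagent, gives the tertiary 2-ethoxyallylic alcohol that serves as cation precursor, its new centre being erased on ionisation.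

Step 5
Reactants: 9 diol
Product: 10 (2E,6S)-10-ethoxy-9-hydroxy-9-methyl-6-(propan-2-yl)-6-[(triethylsilyl)oxy]undeca-2,10-dien-4-one (both C9 epimers)
Conditions: MnO2 (excess), CH2Cl2, rt
Reagents that add atoms: none
Why: Allylic oxidation with MnO2 converts only the secondary allylic alcohol into the (E)-enone, the tertiary alcohol and the enol ether being inert under these neutral conditions.

Step 6
Reactants: 10 enone alcohol; 11 tert-butyldimethylsilyl chloride
Product: 12 (2E,4Z,6R)-4-[(tert-butyldimethylsilyl)oxy]-10-ethoxy-9-methyl-6-(propan-2-yl)-6-[(triethylsilyl)oxy]undeca-2,4,10-trien-9-ol (both C9 epimers)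
Conditions: LDA (2.2 equiv), THF, −78 °C; then TBSCl (1.1 equiv), DMPU, −78 to −30 °C
Reagents that add atoms: tert-butyldimethylsilyl chloride (11), CC(C)(C)[Si](C)(C)Cl
Why: Kinetic α′-deprotonation of the enone (cross-conjugated enolate, after deprotonation of the tertiary hydroxyl) and O-silylation (silyl enol ether formation) should give the 2-silyloxydiene with the Z enol ether geometry favoured by the polar cosolvent, while the hindered tertiary lithium alkoxide is not silylated by TBSCl at low temperature.

Step 7
Reactants: 12 silyloxydiene alcohol; 13 water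
Product: 16 diketo alcohol (3R,3aR,6S,8aS)-3-hydroxy-6,8a-dimethyl-3-(propan-2-yl)perhydroazulene-4,8-dione, via 2-ethoxyallyl cation triflate 14 (not isolated), via O-ethyl oxocarbenium cycloadduct 15 (not isolated)
Conditions: Tf2O (1.2 equiv), 2,6-lutidine (3 equiv), CH2Cl2, −78 to −40 °C; then 48% aq. HF, MeCN, 0 °C to rt
Reagents that add atoms: water (13), O
Why: Triflation of the tertiary alcohol and loss of triflate give the tertiary 2-ethoxyallyl cation 14, which adds across the termini of the tethered (2E,4Z)-2-silyloxydiene, concertedly or by attack of the enol silane carbon on the tertiary cation terminus followed by closure of the enol ether CH2 on the far end of the resulting silyloxyallyl cation, to give 15 with the C3a–C8a and C6–C7 bonds; aqueous HF then hydrolyses the oxocarbenium ion (or its ethyl enol ether) and the silyl enol ether to the two ketones and frees the tertiary alcohol. The closest known reaction is the intramolecular (4+3) cycloaddition of 2-alkoxyallyl cations, generated from alkoxyallylic alcohols with Tf2O and 2,6-lutidine, with dienes held by a three-carbon tether (oxyallyl cation cycloaddition). The five-membered ring closes in the 5-exo mode (C3a onto the cation terminus C8a) and the seven-membered ring is the cycloaddition ring, completed by 7-endo bonding of C7 to the diene terminus C6. C3a is controlled by the C3 carbinol centre, because with the tether perpendicular to the enol ether plane A(1,3) strain against the cis silyloxy group places OTES inside and isopropyl outside so that C3a–H ends cis to isopropyl; C8a follows from the extended transition state, which keeps the ethoxy-bearing central carbon away from the silyloxy-substituted diene and gives the trans ring fusion; C6 follows from the E-propenyl geometry and is removed in step 10. The step needs (4+3) closure to win over (3+2) closure at the oxocarbenium carbon and over proton loss from the cation, which the low temperature, the non-nucleophilic buffer, the placement of the most nucleophilic diene carbon for five-ring closure and the reversibility of the (3+2) mode should secure.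

Step 8
Reactants: 16 diketo alcohol
Product: 17 (3R,3aS,4S,6S,8aS)-3,4-dihydroxy-6,8a-dimethyl-3-(propan-2-yl)perhydroazulen-8-one
Conditions: Me4NBH(OAc)3 (5 equiv), MeCN/AcOH 1:1, −30 to −20 °C
Reagents that add atoms: none
Why: In the Evans–Saksena hydroxyl-directed reduction the C3 hydroxyl binds boron and delivers hydride to the C4 ketone from its own face (that of the angular methyl), which should give the 4S alcohol with C4–OH cis to C3a–H, while the C8 ketone, lacking a β-hydroxyl, is not reduced by this reagent.

Step 9
Reactants: 17 diol ketone; 18 benzoyl chloride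
Product: 19 (3R,3aS,4S,6S,8aS)-3-hydroxy-6,8a-dimethyl-8-oxo-3-(propan-2-yl)perhydroazulen-4-yl benzoate
Conditions: BzCl (1.5 equiv), pyridine, DMAP (cat.), CH2Cl2, 0 °C to rt
Reagents that add atoms: benzoyl chloride (18), O=C(Cl)c1ccccc1
Why: Esterification with the acid chloride occurs only at the secondary C4 hydroxyl, with retention, because the tertiary C3 hydroxyl is too hindered to be acylated.

Step 10
Reactants: 19 keto benzoate
Product: 20 (3R,3aS,4S,8aS)-3-hydroxy-6,8a-dimethyl-8-oxo-3-(propan-2-yl)-1,2,3,3a,4,5,8,8a-octahydroazulen-4-yl benzoate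
Conditions: IBX (3 equiv), DMSO/fluorobenzene 1:2, 70 °C
Reagents that add atoms: none
Why: IBX dehydrogenation of the ketone must pass through its only possible enol (C8a is quaternary), so the double bond can only form between C7 and C6, giving the trisubstituted enone and removing the C6 stereocentre while benzoate and tertiary alcohol survive the neutral conditions.

Step 11
Reactants: 20 enone
Product: 21 (3R,3aS,4S,8S,8aS)-3,8-dihydroxy-6,8a-dimethyl-3-(propan-2-yl)-1,2,3,3a,4,5,8,8a-octahydroazulen-4-yl benzoate
Conditions: NaBH4, CeCl3·7H2O, MeOH, −78 to −40 °C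
Reagents that add atoms: none
Why: In the Luche 1,2-reduction hydride should add to C8 from the face opposite the axial angular methyl on the neighbouring C8a, giving the 8S alcohol (hydroxyl cis to that methyl), the epimer needed for inversion in step 12.

Step 12
Reactants: 21 allylic alcohol; 22 angelic acid
Product: 23 target, (3R,3aS,4S,8R,8aS)-4-(benzoyloxy)-3-hydroxy-6,8a-dimethyl-3-(propan-2-yl)-1,2,3,3a,4,5,8,8a-octahydroazulen-8-yl (Z)-2-methylbut-2-enoate
Conditions: angelic acid (3 equiv), PPh3 (3 equiv), DIAD (3 equiv), toluene, 0 °C to rt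
Reagents that add atoms: angelic acid (22), C/C=C(/C)C(=O)O
Why: Mitsunobu esterification displaces the activated allylic oxygen by angelate in an SN2 step from the face anti to the angular methyl, inverting C8 to R, and the neutral low-temperature conditions without nucleophilic amine should preserve the Z geometry of the angelate and leave the tertiary alcohol alone.

Compound list
1 | (S)-(+)-terpinen-4-ol, (1S)-4-methyl-1-(propan-2-yl)cyclohex-3-en-1-ol | CC1=CC[C@](O)(C(C)C)CC1 | starting material
2 | triethylsilyl trifluoromethanesulfonate | CC[Si](CC)(CC)OS(=O)(=O)C(F)(F)F | starting material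
3 | (S)-terpinen-4-ol triethylsilyl ether | CC1=CC[C@](O[Si](CC)(CC)CC)(C(C)C)CC1 | intermediate
4 | ozone | [O-][O+]=O | starting material
5 | (3S)-6-oxo-3-(propan-2-yl)-3-[(triethylsilyl)oxy]heptanal | O=CC[C@](O[Si](CC)(CC)CC)(C(C)C)CCC(C)=O | intermediate
6 | (E)-1-bromoprop-1-ene | C/C=C/Br | starting material
7 | (5S,8E)-7-hydroxy-5-(propan-2-yl)-5-[(triethylsilyl)oxy]dec-8-en-2-one, both C7 epimers | C/C=C/C(O)C[C@](O[Si](CC)(CC)CC)(C(C)C)CCC(C)=O | intermediate
8 | ethyl vinyl ether | C=COCC | starting material
9 | (6S,9E)-2-ethoxy-3-methyl-6-(propan-2-yl)-6-[(triethylsilyl)oxy]undeca-1,9-diene-3,8-diol, mixture at C3 and C8 | C/C=C/C(O)C[C@](O[Si](CC)(CC)CC)(C(C)C)CCC(C)(O)C(=C)OCC | intermediate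
10 | (2E,6S)-10-ethoxy-9-hydroxy-9-methyl-6-(propan-2-yl)-6-[(triethylsilyl)oxy]undeca-2,10-dien-4-one, both C9 epimers | C/C=C/C(=O)C[C@](O[Si](CC)(CC)CC)(C(C)C)CCC(C)(O)C(=C)OCC | intermediate
11 | tert-butyldimethylsilyl chloride | CC(C)(C)[Si](C)(C)Cl | starting material
12 | (2E,4Z,6R)-4-[(tert-butyldimethylsilyl)oxy]-10-ethoxy-9-methyl-6-(propan-2-yl)-6-[(triethylsilyl)oxy]undeca-2,4,10-trien-9-ol, both C9 epimers | C/C=C/C(O[Si](C)(C)C(C)(C)C)=C/[C@](O[Si](CC)(CC)CC)(C(C)C)CCC(C)(O)C(=C)OCC | intermediate
13 | water | O | starting material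
14 | tertiary 2-ethoxyallyl cation (triflate) formed from 12 | C/C=C/C(O[Si](C)(C)C(C)(C)C)=C/[C@](O[Si](CC)(CC)CC)(C(C)C)CC[C+](C)C(=C)OCC.[O-]S(=O)(=O)C(F)(F)F | intermediate
15 | trans-fused (4+3) cycloadduct as O-ethyl oxocarbenium triflate, with C4–C5 silyl enol ether and C3 triethylsilyl ether | CC[O+]=C1C[C@@H](C)C=C(O[Si](C)(C)C(C)(C)C)[C@@H]2[C@]1(C)CC[C@@]2(O[Si](CC)(CC)CC)C(C)C.[O-]S(=O)(=O)C(F)(F)F | intermediate
16 | (3R,3aR,6S,8aS)-3-hydroxy-6,8a-dimethyl-3-(propan-2-yl)perhydroazulene-4,8-dione (trans ring fusion, C6 methyl cis to C8a methyl) | O=C1C[C@@H](C)CC(=O)[C@@H]2[C@]1(C)CC[C@@]2(O)C(C)C | intermediate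
17 | (3R,3aS,4S,6S,8aS)-3,4-dihydroxy-6,8a-dimethyl-3-(propan-2-yl)perhydroazulen-8-one | O=C1C[C@@H](C)C[C@H](O)[C@@H]2[C@]1(C)CC[C@@]2(O)C(C)C | intermediate
18 | benzoyl chloride | O=C(Cl)c1ccccc1 | starting material
19 | (3R,3aS,4S,6S,8aS)-3-hydroxy-6,8a-dimethyl-8-oxo-3-(propan-2-yl)perhydroazulen-4-yl benzoate | O=C1C[C@@H](C)C[C@H](OC(=O)c3ccccc3)[C@@H]2[C@]1(C)CC[C@@]2(O)C(C)C | intermediate
20 | (3R,3aS,4S,8aS)-3-hydroxy-6,8a-dimethyl-8-oxo-3-(propan-2-yl)-1,2,3,3a,4,5,8,8a-octahydroazulen-4-yl benzoate | O=C1C=C(C)C[C@H](OC(=O)c3ccccc3)[C@@H]2[C@]1(C)CC[C@@]2(O)C(C)C | intermediate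
21 | (3R,3aS,4S,8S,8aS)-3,8-dihydroxy-6,8a-dimethyl-3-(propan-2-yl)-1,2,3,3a,4,5,8,8a-octahydroazulen-4-yl benzoate (C8 hydroxyl cis to the angular methyl) | O[C@H]1C=C(C)C[C@H](OC(=O)c3ccccc3)[C@@H]2[C@]1(C)CC[C@@]2(O)C(C)C | intermediate
22 | angelic acid, (Z)-2-methylbut-2-enoic acid | C/C=C(/C)C(=O)O | starting material
23 | (3R,3aS,4S,8R,8aS)-4-(benzoyloxy)-3-hydroxy-6,8a-dimethyl-3-(propan-2-yl)-1,2,3,3a,4,5,8,8a-octahydroazulen-8-yl (Z)-2-methylbut-2-enoate | C/C=C(/C)C(=O)O[C@@H]1C=C(C)C[C@H](OC(=O)c2ccccc2)[C@@H]2[C@]1(C)CC[C@@]2(O)C(C)C | target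

Total step count: 12. Longest linear sequence: 12 steps (fully linear from 1).

Steps most likely to fail

Step 7. The annulation may stop after the first C–C bond because the silyloxyallyl cation loses its silyl group, or the second bond may close at the oxocarbenium carbon in the (3+2) sense. The fallback replaces the single cycloaddition by two separate ionic ring closures. Setting out from 12, the same ionisation (Tf2O, 2,6-lutidine, −78 °C) is quenched cold with aqueous NaHCO3 to isolate the monocyclic alkylation product, the cyclopentyl enone enol ether F1, in which C3a–C8a is already formed. Mild hydrolysis of its enol ether (oxalic acid, wet THF) gives the methyl ketone F2. Its kinetic methyl-ketone enolate (LiHMDS, THF, −78 to 0 °C) closes the seven-membered ring by intramolecular Michael addition to the (E)-enone, giving the silyl-protected diketone F3. HF in MeCN then returns the route at 16; the C6 epimers converge in step 10.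

Step 12. The activated allylic alcohol may ionise instead of undergoing clean displacement, leading to loss of stereochemical integrity, allylic transposition or elimination, and the angelate may isomerise. The fallback replaces inversion by reagent-controlled reduction and acylation with retention. Setting out from 20, Corey–Bakshi–Shibata reduction (2-methyl-CBS-oxazaborolidine, expected S catalyst with the quaternary C8a as the large group, catecholborane, toluene, −78 °C) delivers hydride to the methyl face and gives the 8R allylic alcohol F4. Yamaguchi acylation through the mixed anhydride F5 (angelic acid, 2,4,6-trichlorobenzoyl chloride, Et3N; then F4, toluene, 80 °C, no nucleophilic catalyst) gives 23 directly.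

Step 8. Exchange of the hindered tertiary hydroxyl onto boron may be too slow, so that reduction is sluggish or not directed and facial selectivity is poor. The fallback uses chelation control with external hydride followed by inversion. Setting out from 16, Narasaka–Prasad reduction (Et2BOMe, NaBH4, THF/MeOH, −78 °C) activates only the chelated C4 ketone and is expected to give the C4-epimeric syn diol F6. Mitsunobu esterification with benzoic acid (PPh3, DIAD, toluene) inverts C4 and installs the benzoate in the same operation, returning the route at 19.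

Further compounds
F1 | step 7 | (E)-1-[2-(1-ethoxyethenyl)-2-methyl-5-(propan-2-yl)-5-(triethylsilyloxy)cyclopentyl]but-2-en-1-one, acyl group cis to the ring methyl and to the silyloxy group | C/C=C/C(=O)[C@@H]1[C@@](C)(C(=C)OCC)CC[C@@]1(O[Si](CC)(CC)CC)C(C)C
F2 | step 7 | (E)-1-[2-acetyl-2-methyl-5-(propan-2-yl)-5-(triethylsilyloxy)cyclopentyl]but-2-en-1-one, same ring configuration as F1 | C/C=C/C(=O)[C@@H]1[C@@](C)(C(C)=O)CC[C@@]1(O[Si](CC)(CC)CC)C(C)C
F3 | step 7 | C3 triethylsilyl ether of 16 (C6 epimers) | O=C1CC(C)CC(=O)[C@@H]2[C@]1(C)CC[C@@]2(O[Si](CC)(CC)CC)C(C)C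
F4 | step 12 | (3R,3aS,4S,8R,8aS)-3,8-dihydroxy-6,8a-dimethyl-3-(propan-2-yl)-1,2,3,3a,4,5,8,8a-octahydroazulen-4-yl benzoate (C8 epimer of 21) | O[C@@H]1C=C(C)C[C@H](OC(=O)c3ccccc3)[C@@H]2[C@]1(C)CC[C@@]2(O)C(C)C
F5 | step 12 | angelic 2,4,6-trichlorobenzoic anhydride | C/C=C(/C)C(=O)OC(=O)c1c(Cl)cc(Cl)cc1Cl
F6 | step 8 | (3R,3aS,4R,6S,8aS)-3,4-dihydroxy-6,8a-dimethyl-3-(propan-2-yl)perhydroazulen-8-one (C4 epimer of 17) | O=C1C[C@@H](C)C[C@@H](O)[C@@H]2[C@]1(C)CC[C@@]2(O)C(C)C
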